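**Retrosynthetic overview**

1. Kanzonol S (17) ⇒ tetrasilyl ether 16 ⇒ E-enal 14 ⇒ 8-allylflavanone 13. The E side chain is grown late from a C8 allyl group (cross-metathesis with methacrolein, aldehyde reduction, acetylation), and the C4 ketone comes from a C4 methyl ether by hydrolysis and oxidation.
2. Key disconnection: ring C of 4-methoxyflavan 11 is opened across C3–C4 and O1–C2 to styrene 8 (ring B, C2=C3) and the 4-methoxy ortho-quinone methide 10 of ring A. This is made in the flask from salicylaldehyde 5 and HC(OMe)3 under a confined chiral Brønsted acid, which also sets C2 (S).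
3. Enabling feature: O1 and C4 sit on the adjacent ring A carbons C8a and C4a, so dearomatised ring A is a 1-oxadiene O1=C8a–C4a=C4. C2 carries the electron-rich catechol ring B, which makes C2=C3 a polarised styrene.
4. Ring order: rings A and B are bought (2,4,6-trihydroxybenzaldehyde, 3,4-dihydroxybenzaldehyde). An aromatic Claisen rearrangement places the C8 carbon and leaves free only the phenol that becomes O1. Ring C is formed last, in the key step.

Key step: step 6

Remark: flavanone numbering (O1, C2, C3, C4, C4a, C5 to C8, C8a) is used for rings A and C; the sense of induction of the chiral acid in step 6 cannot be predicted with certainty, so it is assumed that the catalyst antipode giving 2S is fixed in the first experiment, both antipodes being accessible.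

**Route**

Step 1
Reactants: 1 2,4,6-trihydroxybenzaldehyde
Product: 2 2-hydroxy-4,6-bis(triisopropylsilyloxy)benzaldehyde
Conditions: TIPSCl (2.1 equiv), imidazole, CH2Cl2, 0 °C to rt
Reagents that add atoms: triisopropylsilyl chloride CC(C)[Si](Cl)(C(C)C)C(C)C
Why: Site-selective silylation of phenols: the para hydroxyl and one of the two equivalent ortho hydroxyls react, while the last hydroxyl is held in the hydrogen bond to the formyl oxygen and is shielded against the bulky silyl chloride, so the reaction should stop at the bis-ether.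

Step 2
Reactants: 2 2-hydroxy-4,6-bis(triisopropylsilyloxy)benzaldehyde
Product: 3 2-(allyloxy)-4,6-bis(triisopropylsilyloxy)benzaldehyde
Conditions: allyl alcohol, PPh3, DIAD, THF, 0 °C to rt
Reagents that add atoms: allyl alcohol C=CCO
Why: Mitsunobu etherification of the acidic, hydrogen-bonded phenol with a primary allylic alcohol under neutral conditions that leave the aryl silyl ethers and the aldehyde untouched.

Step 3
Reactants: 3 2-(allyloxy)-4,6-bis(triisopropylsilyloxy)benzaldehyde
Product: 5 3-allyl-2-hydroxy-4,6-bis(triisopropylsilyloxy)benzaldehyde, via ortho-dienone 4 (not isolated)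
Conditions: N,N-diethylaniline, 190 °C
Reagents that add atoms: none
Why: Aromatic Claisen rearrangement ([3,3]-sigmatropic shift, then tautomerisation of dienone 4), which can deliver the allyl group only to C3, the one free ortho position, and gives back the free phenol next to it.

Step 4
Reactants: 6 3,4-dihydroxybenzaldehyde
Product: 7 3,4-bis(tert-butyldimethylsilyloxy)benzaldehyde
Conditions: TBSCl, imidazole, DMF, rt
Reagents that add atoms: tert-butyldimethylsilyl chloride CC(C)(C)[Si](C)(C)Cl
Why: Standard silylation of both catechol hydroxyls, which have no competing site.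

Step 5
Reactants: 7 3,4-bis(tert-butyldimethylsilyloxy)benzaldehyde
Product: 8 3,4-bis(tert-butyldimethylsilyloxy)styrene
Conditions: Ph3PCH3Br, KOtBu, THF, 0 °C to rt
Reagents that add atoms: methyltriphenylphosphonium bromide C[P+](c1ccccc1)(c1ccccc1)c1ccccc1.[Br-]
Why: Wittig methylenation of an aromatic aldehyde with the non-stabilised ylide made in the flask; aryl silyl ethers should tolerate the short exposure to the ylide at 0 °C.

Step 6
Reactants: 5 3-allyl-2-hydroxy-4,6-bis(triisopropylsilyloxy)benzaldehyde; 8 3,4-bis(tert-butyldimethylsilyloxy)styrene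
Product: 11 (2S)-8-allyl-2-[3,4-bis(tert-butyldimethylsilyloxy)phenyl]-4-methoxy-5,7-bis(triisopropylsilyloxy)chromane as a C4 epimer mixture, via dimethyl acetal 9 (not isolated), via methoxy ortho-quinone methide 10 (not isolated)
Conditions: HC(OMe)3 (1.5 equiv), chiral BINOL-derived imidodiphosphorimidate (IDPi) Brønsted acid (5 mol %), 5 Å MS, CH2Cl2, −40 °C
Reagents that add atoms: trimethyl orthoformate COC(OC)OC
Why: Proposed new method: the acid converts 5 with the orthoformate into acetal 9 and ionises it to the 2-hydroxyaryl methoxycarbenium ion, the O-protonated form of ortho-quinone methide 10, paired with the chiral IDPi anion; styrene 8 then adds with its CH2 terminus to the carbenium carbon (C3–C4 bond) while the benzylic cation developing at C2, stabilised by the para silyloxy group, is captured by the phenol oxygen (O1–C2 bond). The closest known reaction types are the achiral Lewis acid-catalysed three-component chroman synthesis from salicylaldehydes, orthoformates and alkenes, the chiral phosphoric acid-catalysed [4+2] cycloadditions of ortho-quinone methides with styrenes and the IDPi-catalysed cycloadditions of styrenes with cationic heterodienes; new is the enantiocontrol of a 4-alkoxy ortho-quinone methide with a simple styrene. Ring C is closed in the intermolecular inverse-electron-demand oxa-[4+2] mode, concerted but asynchronous, the heterodiene O1=C8a–C4a=C4 giving four ring atoms and C2=C3 of the styrene two. C2 is set by the confined chiral anion, which is hydrogen-bonded to the phenolic OH and ion-paired with the carbenium ion and so should leave one face of the heterodiene open to the styrene in a single orientation of its aryl group, and this must hold for both C4 epimers, which are formed as a mixture that is erased in step 8. The step needs head-to-tail regiochemistry, secured by the polarity match of the nucleophilic styrene terminus with the electrophilic C4; it needs site selectivity for O1, secured because the only free phenol of 5 is the one next to the allyl group; and it needs chemoselectivity for the styrene over the allyl alkene, secured by the far higher nucleophilicity of the 4-silyloxystyrene. The silyloxy groups of ring A make the ionisation easy at low temperature, where oligomerisation of the styrene and re-ionisation of the product at C4 should be slow.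

Step 7
Reactants: 11 (2S)-8-allyl-2-[3,4-bis(tert-butyldimethylsilyloxy)phenyl]-4-methoxy-5,7-bis(triisopropylsilyloxy)chromane (C4 epimer mixture)
Product: 12 (2S)-8-allyl-2-[3,4-bis(tert-butyldimethylsilyloxy)phenyl]-5,7-bis(triisopropylsilyloxy)chroman-4-ol (C4 epimer mixture)
Conditions: PPTS (cat.), THF/H2O (4:1), 0 °C to rt
Reagents that add atoms: water O
Why: SN1 solvolysis of a benzylic methyl ether: ionisation at C4 is assisted by O1 and the two silyloxy groups of ring A and water in large excess captures the cation, while C2 is untouched because this weak acid does not activate the O1–C2 bond; any flav-3-ene formed by loss of H3 should re-enter by protonation at C3.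

Step 8
Reactants: 12 (2S)-8-allyl-2-[3,4-bis(tert-butyldimethylsilyloxy)phenyl]-5,7-bis(triisopropylsilyloxy)chroman-4-ol (C4 epimer mixture)
Product: 13 (2S)-8-allyl-2-[3,4-bis(tert-butyldimethylsilyloxy)phenyl]-5,7-bis(triisopropylsilyloxy)chroman-4-one
Conditions: Dess–Martin periodinane, NaHCO3, CH2Cl2, 0 °C
Reagents that add atoms: none
Why: Dess–Martin oxidation of the secondary benzylic alcohol under buffered conditions converges both C4 epimers to one ketone and does not enolise or open the flavanone, so C2 stays S.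

Step 9
Reactants: 13 (2S)-8-allyl-2-[3,4-bis(tert-butyldimethylsilyloxy)phenyl]-5,7-bis(triisopropylsilyloxy)chroman-4-one
Product: 14 (2E)-4-[(2S)-2-[3,4-bis(tert-butyldimethylsilyloxy)phenyl]-4-oxo-5,7-bis(triisopropylsilyloxy)chroman-8-yl]-2-methylbut-2-enal
Conditions: methacrolein (10 equiv), second-generation Hoveyda–Grubbs catalyst RuCl2(SIMes)(=CH-C6H4-2-OiPr) (5 mol %), CH2Cl2, 40 °C
Reagents that add atoms: methacrolein C=C(C)C=O
Why: Olefin cross-metathesis of a terminal alkene with the electron-poor 1,1-disubstituted alkene methacrolein, which does not homodimerise and should give the trisubstituted enal as the thermodynamically favoured E isomer (formyl group trans to the benzylic CH2).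

Step 10
Reactants: 14 (2E)-4-[(2S)-2-[3,4-bis(tert-butyldimethylsilyloxy)phenyl]-4-oxo-5,7-bis(triisopropylsilyloxy)chroman-8-yl]-2-methylbut-2-enal
Product: 15 (2S)-2-[3,4-bis(tert-butyldimethylsilyloxy)phenyl]-8-[(2E)-4-hydroxy-3-methylbut-2-en-1-yl]-5,7-bis(triisopropylsilyloxy)chroman-4-one
Conditions: NaBH4, EtOH/CH2Cl2, −78 °C
Reagents that add atoms: none
Why: Chemoselective 1,2-reduction of an aldehyde in the presence of a ketone with NaBH4 at low temperature: the enal should react much faster than the hindered, electron-rich aryl ketone at C4, which is flanked by the C5 silyloxy group.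

Step 11
Reactants: 15 (2S)-2-[3,4-bis(tert-butyldimethylsilyloxy)phenyl]-8-[(2E)-4-hydroxy-3-methylbut-2-en-1-yl]-5,7-bis(triisopropylsilyloxy)chroman-4-one
Product: 16 (2E)-4-[(2S)-2-[3,4-bis(tert-butyldimethylsilyloxy)phenyl]-4-oxo-5,7-bis(triisopropylsilyloxy)chroman-8-yl]-2-methylbut-2-en-1-yl acetate
Conditions: Ac2O, pyridine, DMAP (cat.), CH2Cl2, 0 °C
Reagents that add atoms: acetic anhydride CC(=O)OC(C)=O
Why: Acylation of the only free hydroxyl by nucleophilic catalysis with DMAP, under conditions too mild to open the 5-O-silylated flavanone.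

Step 12
Reactants: 16 (2E)-4-[(2S)-2-[3,4-bis(tert-butyldimethylsilyloxy)phenyl]-4-oxo-5,7-bis(triisopropylsilyloxy)chroman-8-yl]-2-methylbut-2-en-1-yl acetate
Product: 17 Kanzonol S, (2E)-4-[(2S)-2-(3,4-dihydroxyphenyl)-5,7-dihydroxy-4-oxochroman-8-yl]-2-methylbut-2-en-1-yl acetate
Conditions: TBAF, AcOH (1:1), THF, 0 °C to rt
Reagents that add atoms: none
Why: Fluoride-induced cleavage of all four aryl silyl ethers, buffered with acetic acid so that no phenoxide is formed that could open ring C by a retro-oxa-Michael reaction (loss of the C2 configuration) or attack the allylic acetate.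

**Compound list**

1 | 2,4,6-trihydroxybenzaldehyde | O=Cc1c(O)cc(O)cc1O | starting material
2 | 2-hydroxy-4,6-bis(triisopropylsilyloxy)benzaldehyde | O=Cc1c(O)cc(O[Si](C(C)C)(C(C)C)C(C)C)cc1O[Si](C(C)C)(C(C)C)C(C)C | intermediate
3 | 2-(allyloxy)-4,6-bis(triisopropylsilyloxy)benzaldehyde | C=CCOc1cc(O[Si](C(C)C)(C(C)C)C(C)C)cc(O[Si](C(C)C)(C(C)C)C(C)C)c1C=O | intermediate
4 | 5-allyl-6-oxo-2,4-bis(triisopropylsilyloxy)cyclohexa-1,3-diene-1-carbaldehyde (ortho-dienone, racemic, not isolated) | O=CC1=C(O[Si](C(C)C)(C(C)C)C(C)C)C=C(O[Si](C(C)C)(C(C)C)C(C)C)C(CC=C)C1=O | intermediate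
5 | 3-allyl-2-hydroxy-4,6-bis(triisopropylsilyloxy)benzaldehyde | C=CCc1c(O)c(C=O)c(O[Si](C(C)C)(C(C)C)C(C)C)cc1O[Si](C(C)C)(C(C)C)C(C)C | intermediate
6 | 3,4-dihydroxybenzaldehyde | O=Cc1ccc(O)c(O)c1 | starting material
7 | 3,4-bis(tert-butyldimethylsilyloxy)benzaldehyde | O=Cc1ccc(O[Si](C)(C)C(C)(C)C)c(O[Si](C)(C)C(C)(C)C)c1 | intermediate
8 | 3,4-bis(tert-butyldimethylsilyloxy)styrene | C=Cc1ccc(O[Si](C)(C)C(C)(C)C)c(O[Si](C)(C)C(C)(C)C)c1 | intermediate
9 | 2-allyl-6-(dimethoxymethyl)-3,5-bis(triisopropylsilyloxy)phenol (dimethyl acetal, not isolated) | C=CCc1c(O)c(C(OC)OC)c(O[Si](C(C)C)(C(C)C)C(C)C)cc1O[Si](C(C)C)(C(C)C)C(C)C | intermediate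
10 | 2-allyl-6-(methoxymethylidene)-3,5-bis(triisopropylsilyloxy)cyclohexa-2,4-dien-1-one (4-methoxy ortho-quinone methide, present as its O-protonated ion pair with the catalyst anion, not isolated) | C=CCC1=C(O[Si](C(C)C)(C(C)C)C(C)C)C=C(O[Si](C(C)C)(C(C)C)C(C)C)C(=COC)C1=O | intermediate
11 | (2S)-8-allyl-2-[3,4-bis(tert-butyldimethylsilyloxy)phenyl]-4-methoxy-5,7-bis(triisopropylsilyloxy)chromane (C4 epimer mixture) | C=CCc1c(O[Si](C(C)C)(C(C)C)C(C)C)cc(O[Si](C(C)C)(C(C)C)C(C)C)c2c1O[C@H](c1ccc(O[Si](C)(C)C(C)(C)C)c(O[Si](C)(C)C(C)(C)C)c1)CC2OC | intermediate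
12 | (2S)-8-allyl-2-[3,4-bis(tert-butyldimethylsilyloxy)phenyl]-5,7-bis(triisopropylsilyloxy)chroman-4-ol (C4 epimer mixture) | C=CCc1c(O[Si](C(C)C)(C(C)C)C(C)C)cc(O[Si](C(C)C)(C(C)C)C(C)C)c2c1O[C@H](c1ccc(O[Si](C)(C)C(C)(C)C)c(O[Si](C)(C)C(C)(C)C)c1)CC2O | intermediate
13 | (2S)-8-allyl-2-[3,4-bis(tert-butyldimethylsilyloxy)phenyl]-5,7-bis(triisopropylsilyloxy)chroman-4-one | C=CCc1c(O[Si](C(C)C)(C(C)C)C(C)C)cc(O[Si](C(C)C)(C(C)C)C(C)C)c2c1O[C@H](c1ccc(O[Si](C)(C)C(C)(C)C)c(O[Si](C)(C)C(C)(C)C)c1)CC2=O | intermediate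
14 | (2E)-4-[(2S)-2-[3,4-bis(tert-butyldimethylsilyloxy)phenyl]-4-oxo-5,7-bis(triisopropylsilyloxy)chroman-8-yl]-2-methylbut-2-enal | O=C/C(C)=C/Cc1c(O[Si](C(C)C)(C(C)C)C(C)C)cc(O[Si](C(C)C)(C(C)C)C(C)C)c2c1O[C@H](c1ccc(O[Si](C)(C)C(C)(C)C)c(O[Si](C)(C)C(C)(C)C)c1)CC2=O | intermediate
15 | (2S)-2-[3,4-bis(tert-butyldimethylsilyloxy)phenyl]-8-[(2E)-4-hydroxy-3-methylbut-2-en-1-yl]-5,7-bis(triisopropylsilyloxy)chroman-4-one | OC/C(C)=C/Cc1c(O[Si](C(C)C)(C(C)C)C(C)C)cc(O[Si](C(C)C)(C(C)C)C(C)C)c2c1O[C@H](c1ccc(O[Si](C)(C)C(C)(C)C)c(O[Si](C)(C)C(C)(C)C)c1)CC2=O | intermediate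
16 | (2E)-4-[(2S)-2-[3,4-bis(tert-butyldimethylsilyloxy)phenyl]-4-oxo-5,7-bis(triisopropylsilyloxy)chroman-8-yl]-2-methylbut-2-en-1-yl acetate | CC(=O)OC/C(C)=C/Cc1c(O[Si](C(C)C)(C(C)C)C(C)C)cc(O[Si](C(C)C)(C(C)C)C(C)C)c2c1O[C@H](c1ccc(O[Si](C)(C)C(C)(C)C)c(O[Si](C)(C)C(C)(C)C)c1)CC2=O | intermediate
17 | Kanzonol S | CC(=O)OC/C(C)=C/Cc1c(O)cc(O)c2c1O[C@H](c1ccc(O)c(O)c1)CC2=O | target

**Summary**

Total step count: 12. Longest linear sequence: 10 steps (steps 1, 2, 3, 6, 7, 8, 9, 10, 11, 12); the styrene branch (steps 4, 5) joins at step 6.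

**Steps most likely to fail**

Step 6 (Proposed new method). The chiral anion may discriminate the two faces at C2 poorly, or in different senses for the two C4 epimers, and acid-induced oligomerisation of the styrene may outrun the cycloaddition. The fallback uses known chemistry and sets out from 5 and 8. With trimethyl orthoformate and achiral Sc(OTf)3 in CH2Cl2 they should give racemic 8-allyl-2-[3,4-bis(tert-butyldimethylsilyloxy)phenyl]-4-methoxy-5,7-bis(triisopropylsilyloxy)chromane F1 through 9 and 10. Hydrolysis (PPTS, THF/H2O) should give the racemic chroman-4-ol F2 and Dess–Martin oxidation (NaHCO3, CH2Cl2) the racemic chroman-4-one F3. A kinetic resolution by asymmetric transfer hydrogenation with RuCl(p-cymene)[(R,R)-TsDPEN] and HCO2H/Et3N should then reduce the 2R enantiomer to the cis (2R,4R)-chroman-4-ol F4. This leaves the 2S ketone, which is compound 13, where the route is rejoined.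

Step 7. Ionisation at C4 may be followed by loss of H3 to the flav-3-ene and its oligomers instead of capture by water, and prolonged acid may start to cleave aryl silyl ethers. The fallback replaces solvolysis by hydride abstraction and sets out from 11. DDQ in CH2Cl2/pH 7 buffer at 0 °C should take the C4 hydride, which is activated by the methoxy group and ring A more strongly than the CH2 of the allyl group. Water should convert the resulting methoxy oxocarbenium ion directly into ketone 13, where the route is rejoined with steps 7 and 8 replaced by one oxidation; no new compound is made.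

Step 9. Ruthenium hydride species may isomerise the allyl group into the conjugated propenyl arene, and turnover with the electron-poor partner next to the crowded ring A may be low. The fallback builds the enal by carbonyl olefination and sets out from 13. Oxidative cleavage of the allyl alkene (OsO4 cat., NaIO4, 2,6-lutidine, dioxane/H2O) should give 2-[(2S)-2-[3,4-bis(tert-butyldimethylsilyloxy)phenyl]-4-oxo-5,7-bis(triisopropylsilyloxy)chroman-8-yl]acetaldehyde F5. Wittig reaction with the stabilised ylide 2-(triphenylphosphoranylidene)propanal in CH2Cl2 should attack only the aldehyde and give the E-enal 14, where the route is rejoined.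

**Further compounds**

F1 | step 6 | racemic 8-allyl-2-[3,4-bis(tert-butyldimethylsilyloxy)phenyl]-4-methoxy-5,7-bis(triisopropylsilyloxy)chromane | C=CCc1c(O[Si](C(C)C)(C(C)C)C(C)C)cc(O[Si](C(C)C)(C(C)C)C(C)C)c2c1OC(c1ccc(O[Si](C)(C)C(C)(C)C)c(O[Si](C)(C)C(C)(C)C)c1)CC2OC
F2 | step 6 | racemic 8-allyl-2-[3,4-bis(tert-butyldimethylsilyloxy)phenyl]-5,7-bis(triisopropylsilyloxy)chroman-4-ol | C=CCc1c(O[Si](C(C)C)(C(C)C)C(C)C)cc(O[Si](C(C)C)(C(C)C)C(C)C)c2c1OC(c1ccc(O[Si](C)(C)C(C)(C)C)c(O[Si](C)(C)C(C)(C)C)c1)CC2O
F3 | step 6 | racemic 8-allyl-2-[3,4-bis(tert-butyldimethylsilyloxy)phenyl]-5,7-bis(triisopropylsilyloxy)chroman-4-one | C=CCc1c(O[Si](C(C)C)(C(C)C)C(C)C)cc(O[Si](C(C)C)(C(C)C)C(C)C)c2c1OC(c1ccc(O[Si](C)(C)C(C)(C)C)c(O[Si](C)(C)C(C)(C)C)c1)CC2=O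
F4 | step 6 | (2R,4R)-8-allyl-2-[3,4-bis(tert-butyldimethylsilyloxy)phenyl]-5,7-bis(triisopropylsilyloxy)chroman-4-ol | C=CCc1c(O[Si](C(C)C)(C(C)C)C(C)C)cc(O[Si](C(C)C)(C(C)C)C(C)C)c2c1O[C@@H](c1ccc(O[Si](C)(C)C(C)(C)C)c(O[Si](C)(C)C(C)(C)C)c1)C[C@H]2O
F0 | step 7 | none | none
F5 | step 9 | 2-[(2S)-2-[3,4-bis(tert-butyldimethylsilyloxy)phenyl]-4-oxo-5,7-bis(triisopropylsilyloxy)chroman-8-yl]acetaldehyde | O=CCc1c(O[Si](C(C)C)(C(C)C)C(C)C)cc(O[Si](C(C)C)(C(C)C)C(C)C)c2c1O[C@H](c1ccc(O[Si](C)(C)C(C)(C)C)c(O[Si](C)(C)C(C)(C)C)c1)CC2=O
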